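The plan rests on cutting C3a'–C4' and C7'–C7a' of the central resorcinol ring (C3a', C4', C5', C6', C7', C7a'). That ring shares its C3a'–C7a' edge with the second dihydrofuran (O1', C2', C3'), so C7a' and C3a' are read as carbonyl and α-carbon of a γ-butyrolactone. C4', which bears C3 of the styryl-carrying dihydrobenzofuran, is read as an enone β-carbon. The precursors are an enantiopure trans-β,γ-diaryl lactone, activated as its silyl ketene acetal, and a C3-tethered (E)-methyl enone. One telescoped Michael–Claisen operation joins them, closes the carbocycle and restores the oxacycle as a vinylogous ester. Late dehydrogenation erases the two new sp3 centres.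

Key step: step 11

Locants: unprimed atoms belong to the styryl-bearing dihydrobenzofuran, primed atoms to the second benzofuran unit.
Assumption: the sense of induction of Rh2(R-PTTL)4 (2S) and of the (R,R)-TsDPEN ruthenium catalyst (R carbinol) is inferred from closely related substrates; if either proves opposite, the equally available antipodal catalyst is used.

Step 1
Reactants: 1 4'-methoxyacetophenone; 2 1-bromo-3,5-dimethoxybenzene
Product: 3 2-(3,5-dimethoxyphenyl)-1-(4-methoxyphenyl)ethan-1-one
Conditions: Pd2(dba)3 (1 mol %), Xantphos (2.4 mol %), NaOtBu (1.3 equiv), THF, 70 °C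
Reagents that add atoms: none
Why: Palladium-catalysed ketone enolate α-arylation joins the methyl carbon of 1 to the ipso carbon of 2 without regiochemical ambiguity (no Friedel–Crafts competition from the more electron-rich ring), and the more stabilised, bulkier product enolate resists a second arylation.

Step 2
Reactants: 3 2-(3,5-dimethoxyphenyl)-1-(4-methoxyphenyl)ethan-1-one; 4 ethyl bromoacetate
Product: 5 ethyl (±)-3-(3,5-dimethoxyphenyl)-4-(4-methoxyphenyl)-4-oxobutanoate
Conditions: LiN(SiMe3)2 (1.05 equiv), THF, −78 °C; then 4, −78 °C → rt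
Reagents that add atoms: none
Why: SN2 C-alkylation of the stabilised deoxybenzoin enolate by the reactive α-bromo ester; the new centre is racemic and stays configurationally labile, which step 3 exploits.

Step 3
Reactants: 5 ethyl (±)-3-(3,5-dimethoxyphenyl)-4-(4-methoxyphenyl)-4-oxobutanoate
Product: 7 (4R,5R)-4-(3,5-dimethoxyphenyl)-5-(4-methoxyphenyl)dihydrofuran-2(3H)-one (cis-lactone), via hydroxy ester 6 (not isolated)
Conditions: RuCl[(R,R)-TsDPEN](p-cymene) (1 mol %), HCO2H/Et3N (1:1), EtOAc, 40 °C; then PPTS (cat.), toluene, 60 °C; recrystallisation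
Reagents that add atoms: none
Why: Noyori–Ikariya asymmetric transfer hydrogenation with dynamic kinetic resolution: Et3N racemises the acidic α-aryl ketone centre faster than reduction, the (R,R)-catalyst sets the R carbinol as for simple aryl ketones, and hydride delivery anti to the α-aryl group (Felkin–Anh) selects the 3R antipode, so 6 lactonises to the cis-lactone, which is freed by crystallisation from any trans isomer (that isomer carries the opposite C4 configuration).

Step 4
Reactants: 7 (4R,5R)-cis-lactone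
Product: 8 (4R,5S)-4-(3,5-dimethoxyphenyl)-5-(4-methoxyphenyl)dihydrofuran-2(3H)-one (trans-lactone)
Conditions: CF3CO2H/CH2Cl2 (1:4), 0 °C → rt, stopped at equilibrium
Reagents that add atoms: none
Why: Acid-induced alkyl–oxygen heterolysis (the ionisation that cleaves p-methoxybenzyl esters, and the benzylic C–O epimerisation known from furofuran lignans) gives a p-anisyl cation that re-closes reversibly and funnels to the less strained trans-lactone, inverting only C5 while C4 keeps its configuration; short exposure limits E1 loss of the C4 proton.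

Step 5
Reactants: 9 methyl 2-(5-bromo-2-hydroxyphenyl)acetate; 10 4-methoxybenzyl chloride
Product: 11 methyl 2-{5-bromo-2-[(4-methoxybenzyl)oxy]phenyl}acetate
Conditions: K2CO3 (1.5 equiv), NaI (cat.), DMF, rt
Reagents that add atoms: none
Why: Williamson ether synthesis: the phenoxide is alkylated by the activated benzylic chloride faster than it can lactonise onto the neighbouring ester at room temperature.

Step 6
Reactants: 11 methyl 2-{5-bromo-2-[(4-methoxybenzyl)oxy]phenyl}acetate
Product: 12 methyl 2-{5-bromo-2-[(4-methoxybenzyl)oxy]phenyl}-2-diazoacetate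
Conditions: p-ABSA (1.2 equiv), DBU, MeCN, 0 °C → rt
Reagents that add atoms: 4-acetamidobenzenesulfonyl azide (p-ABSA), CC(=O)Nc1ccc(cc1)S(=O)(=O)N=[N+]=[N-]
Why: Regitz diazo transfer to the DBU-generated arylacetate enolate, the standard entry to donor/acceptor aryldiazoacetates.

Step 7
Reactants: 12 methyl 2-{5-bromo-2-[(4-methoxybenzyl)oxy]phenyl}-2-diazoacetate
Product: 13 methyl (2S,3R)-5-bromo-2-(4-methoxyphenyl)-2,3-dihydrobenzofuran-3-carboxylate (cis)
Conditions: Rh2(R-PTTL)4 (dirhodium tetrakis[N-phthaloyl-(R)-tert-leucinate], 1 mol %), toluene, −60 °C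
Reagents that add atoms: none
Why: Intramolecular 1,5 C–H insertion of the donor/acceptor rhodium carbene into the ether-activated p-methoxybenzylic C–H closes the dihydrofuran; the chiral carboxylate pocket sets C2 as S and the concerted insertion delivers C3 kinetically cis (3R).

Step 8
Reactants: 13 cis ester
Product: 14 methyl (2S,3S)-5-bromo-2-(4-methoxyphenyl)-2,3-dihydrobenzofuran-3-carboxylate (trans)
Conditions: NaOMe (0.3 equiv), MeOH, rt
Reagents that add atoms: none
Why: Ester-enolate epimerisation under thermodynamic control inverts only C3 and relieves the cis aryl/ester eclipsing, while the non-acidic C2 is retained; catalytic methoxide at room temperature keeps E1cB opening of the ring in check.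

Step 9
Reactants: 14 trans ester
Product: 15 [(2S,3R)-5-bromo-2-(4-methoxyphenyl)-2,3-dihydrobenzofuran-3-yl]methanol (trans)
Conditions: i-Bu2AlH (2.5 equiv), CH2Cl2, −78 → 0 °C; aqueous work-up
Reagents that add atoms: none
Why: Hydride reduction of the ester with excess i-Bu2AlH runs through to the primary alcohol and leaves aryl bromide, ethers and both stereocentres untouched (the C3 descriptor becomes R only through a change of CIP priorities).

Step 10
Reactants: 15 trans alcohol; 16 1-(triphenylphosphoranylidene)propan-2-one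
Product: 18 (E)-4-[(2S,3S)-5-bromo-2-(4-methoxyphenyl)-2,3-dihydrobenzofuran-3-yl]but-3-en-2-one, via aldehyde 17 (not isolated)
Conditions: Dess–Martin periodinane (1.2 equiv), CH2Cl2, 0 °C → rt; then 16 (2.5 equiv), rt
Reagents that add atoms: none
Why: Dess–Martin oxidation under non-basic conditions followed by Wittig olefination with the stabilised ylide in the same flask avoids handling the enolisable α-aryl-β-aryloxy aldehyde and gives the E-enone, the trans ring being the thermodynamic arrangement in any case.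

Step 11
Reactants: 8 (4R,5S)-trans-lactone (1.3 equiv); 18 (E)-enone
Product: 22 (2S,3R)-4-[(2S,3S)-5-bromo-2-(4-methoxyphenyl)-2,3-dihydrobenzofuran-3-yl]-3-(3,5-dimethoxyphenyl)-2-(4-methoxyphenyl)-3,3a,4,5-tetrahydrobenzofuran-6(2H)-one (C3a'/C4' unassigned), via silyl ketene acetal 19 (not isolated), via silyl enol ether adduct 20 (not isolated), via hydroxy dione 21 (not isolated)
Conditions: 8, LiN(i-Pr)2 (1.1 equiv), THF, −78 °C, then TMSCl, → 0 °C, volatiles removed, residue taken up in toluene and filtered; 18, Tf2NH (5 mol %), toluene, −78 °C; KOtBu (3 equiv), THF/t-BuOH, 0 °C → rt; 1 M HCl to pH 3, then PPTS (cat.), rt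
Reagents that add atoms: none
Why: Proposed new method: the neutral silyl ketene acetal 19 adds 1,4 to the silyl-activated enone (Mukaiyama–Michael, forms C3a'–C4'), KOtBu unmasks enol ether 20, the internal enolate equilibrates through t-BuOH to the C7' methyl enolate, this acylates on the lactone carbonyl C7a' with release of the C2' alkoxide, and acid finally returns the C2' hydroxyl to C7a' with loss of water. The closest known chemistry is the Michael–Claisen (dimedone-type) annulation of ester enolates with methyl enones and the base cyclisation of 5-oxohexanoates to cyclohexane-1,3-diones; new here are a γ-lactone as acyl donor and its re-closure in the same flask. The carbocycle closes 6-(enolexo)-exo-trig, the only strain-free option because the C5' enolate or a C3a' anion could form only four-membered rings, and the oxacycle re-forms by 5-exo-trig hemiketalisation at C7a' followed by dehydration to the conjugated vinylogous ester (C6' is out of reach). C3a' is set by attack anti to the C3' aryl group and C4' by the enone face left open by the C2 aryl group, but neither needs control since both become sp2 in step 12, while C2, C3, C2' and C3' are untouched: C3–H loses its vinylogous acidity once the enone is consumed, and even an SN1 closure at the p-anisyl carbon C2' would return the trans ring. The selectivity needed is 1,4-addition over γ-deprotonation at C3 (which would expel the O1 phenoxide) and over 1,2-addition; it is secured because no base is present while the enone exists and because ketone 1,2-addition of silyl ketene acetals is slow and reversible. Retro-Michael cleavage in the base stage is disfavoured by the poor leaving ability of an unstabilised lactone enolate and by irreversible formation of the dione anion.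

Step 12
Reactants: 22 tetrahydrobenzofuran-6(2H)-one
Product: 26 (2S,3S)-4-[(2S,3S)-5-bromo-2-(4-methoxyphenyl)-2,3-dihydrobenzofuran-3-yl]-3-(3,5-dimethoxyphenyl)-2-(4-methoxyphenyl)-2,3-dihydrobenzofuran-6-ol, via selenide 23 (not isolated), via selenoxide 24 (not isolated), via cross-conjugated dienone 25 (not isolated)
Conditions: LiN(i-Pr)2 (1.2 equiv), THF, −78 °C; PhSeBr (1.2 equiv), −78 °C; then H2O2 (30 %), pyridine, CH2Cl2, 0 °C → rt
Reagents that add atoms: none
Why: LiN(i-Pr)2 removes the kinetically favoured α' proton at C5' of the vinylogous ester, PhSeBr enters anti to the bulky C4' substituent and hence syn to C4'–H, and selenoxide syn-elimination gives the dienone whose C3a'–H tautomerises at once to the C6' phenol, an oxidation that touches neither dihydrofuran C–H nor the aryl bromide (quinone oxidants and aerobic divalent palladium are avoided for that reason).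

Step 13
Reactants: 26 bromo phenol; 27 3,5-dimethoxystyrene
Product: 28 (2S,3S)-4-{(2S,3S)-5-[(E)-3,5-dimethoxystyryl]-2-(4-methoxyphenyl)-2,3-dihydrobenzofuran-3-yl}-3-(3,5-dimethoxyphenyl)-2-(4-methoxyphenyl)-2,3-dihydrobenzofuran-6-ol
Conditions: Pd2(dba)3 (2.5 mol %), [HP(t-Bu)3]BF4 (10 mol %), Cy2NMe (2.5 equiv), 1,4-dioxane, 70 °C
Reagents that add atoms: none
Why: Mizoroki–Heck coupling of the unhindered C5 bromide at the terminal styrene carbon gives the E-stilbene by syn-insertion and syn-β-hydride elimination; the bulky electron-rich phosphine lets zerovalent palladium insert into the deactivated bromide at moderate temperature, and the free phenol is tolerated.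

Step 14
Reactants: 28 hexamethyl ether
Product: 29 trans-diptoindonesin B
Conditions: BBr3 (1 M in CH2Cl2, 14 equiv), CH2Cl2, −78 → 0 °C; then ice-water
Reagents that add atoms: none
Why: Lewis-acid aryl methyl ether cleavage (bromide attack on the boron-activated O-methyl groups), as used for methylated stilbenoids; any transient C2–O or C2'–O ionisation re-closes to the thermodynamically preferred trans rings because C3 and C3' are not touched, and the stilbene has no arene within reach for cyclisation.

Compound list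
1 | 4'-methoxyacetophenone | CC(=O)c1ccc(OC)cc1 | starting material
2 | 1-bromo-3,5-dimethoxybenzene | COc1cc(Br)cc(OC)c1 | starting material
3 | 2-(3,5-dimethoxyphenyl)-1-(4-methoxyphenyl)ethan-1-one | COc1ccc(cc1)C(=O)Cc1cc(OC)cc(OC)c1 | intermediate
4 | ethyl bromoacetate | CCOC(=O)CBr | starting material
5 | ethyl (±)-3-(3,5-dimethoxyphenyl)-4-(4-methoxyphenyl)-4-oxobutanoate | CCOC(=O)CC(c1cc(OC)cc(OC)c1)C(=O)c1ccc(OC)cc1 | intermediate
6 | ethyl (3R,4R)-3-(3,5-dimethoxyphenyl)-4-hydroxy-4-(4-methoxyphenyl)butanoate | CCOC(=O)C[C@H](c1cc(OC)cc(OC)c1)[C@@H](O)c1ccc(OC)cc1 | intermediate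
7 | (4R,5R)-4-(3,5-dimethoxyphenyl)-5-(4-methoxyphenyl)dihydrofuran-2(3H)-one (cis) | O=C1C[C@H](c2cc(OC)cc(OC)c2)[C@H](c2ccc(OC)cc2)O1 | intermediate
8 | (4R,5S)-4-(3,5-dimethoxyphenyl)-5-(4-methoxyphenyl)dihydrofuran-2(3H)-one (trans) | O=C1C[C@H](c2cc(OC)cc(OC)c2)[C@@H](c2ccc(OC)cc2)O1 | intermediate
9 | methyl 2-(5-bromo-2-hydroxyphenyl)acetate | COC(=O)Cc1cc(Br)ccc1O | starting material
10 | 4-methoxybenzyl chloride | COc1ccc(CCl)cc1 | starting material
11 | methyl 2-{5-bromo-2-[(4-methoxybenzyl)oxy]phenyl}acetate | COC(=O)Cc1cc(Br)ccc1OCc1ccc(OC)cc1 | intermediate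
12 | methyl 2-{5-bromo-2-[(4-methoxybenzyl)oxy]phenyl}-2-diazoacetate | COC(=O)C(=[N+]=[N-])c1cc(Br)ccc1OCc1ccc(OC)cc1 | intermediate
13 | methyl (2S,3R)-5-bromo-2-(4-methoxyphenyl)-2,3-dihydrobenzofuran-3-carboxylate (cis) | COc1ccc([C@H]2Oc3ccc(Br)cc3[C@H]2C(=O)OC)cc1 | intermediate
14 | methyl (2S,3S)-5-bromo-2-(4-methoxyphenyl)-2,3-dihydrobenzofuran-3-carboxylate (trans) | COc1ccc([C@H]2Oc3ccc(Br)cc3[C@@H]2C(=O)OC)cc1 | intermediate
15 | [(2S,3R)-5-bromo-2-(4-methoxyphenyl)-2,3-dihydrobenzofuran-3-yl]methanol (trans) | COc1ccc([C@H]2Oc3ccc(Br)cc3[C@@H]2CO)cc1 | intermediate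
16 | 1-(triphenylphosphoranylidene)propan-2-one | CC(=O)C=P(c1ccccc1)(c1ccccc1)c1ccccc1 | starting material
17 | (2S,3S)-5-bromo-2-(4-methoxyphenyl)-2,3-dihydrobenzofuran-3-carbaldehyde (trans) | COc1ccc([C@H]2Oc3ccc(Br)cc3[C@@H]2C=O)cc1 | intermediate
18 | (E)-4-[(2S,3S)-5-bromo-2-(4-methoxyphenyl)-2,3-dihydrobenzofuran-3-yl]but-3-en-2-one | COc1ccc([C@H]2Oc3ccc(Br)cc3[C@@H]2/C=C/C(C)=O)cc1 | intermediate
19 | {[(4R,5S)-4-(3,5-dimethoxyphenyl)-5-(4-methoxyphenyl)-4,5-dihydrofuran-2-yl]oxy}trimethylsilane | C[Si](C)(C)OC1=C[C@H](c2cc(OC)cc(OC)c2)[C@@H](c2ccc(OC)cc2)O1 | intermediate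
20 | lactone 8 carrying at its α-carbon (C3a') the group CH(C4')[(2S,3S)-dihydrobenzofuran-3-yl]–CH=C(CH3)OSiMe3 (C3a', C4' and enol ether geometry unassigned) | COc1ccc([C@H]2Oc3ccc(Br)cc3[C@@H]2C(C=C(C)O[Si](C)(C)C)C2[C@H](c3cc(OC)cc(OC)c3)[C@@H](c3ccc(OC)cc3)OC2=O)cc1 | intermediate
21 | 5-[(2S,3S)-5-bromo-2-(4-methoxyphenyl)-2,3-dihydrobenzofuran-3-yl]-4-[(1R,2S)-1-(3,5-dimethoxyphenyl)-2-hydroxy-2-(4-methoxyphenyl)ethyl]cyclohexane-1,3-dione (ring centres unassigned) | COc1ccc([C@H]2Oc3ccc(Br)cc3[C@@H]2C2CC(=O)CC(=O)C2[C@H](c2cc(OC)cc(OC)c2)[C@H](O)c2ccc(OC)cc2)cc1 | intermediate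
22 | (2S,3R)-4-[(2S,3S)-5-bromo-2-(4-methoxyphenyl)-2,3-dihydrobenzofuran-3-yl]-3-(3,5-dimethoxyphenyl)-2-(4-methoxyphenyl)-3,3a,4,5-tetrahydrobenzofuran-6(2H)-one (C3a', C4' unassigned) | COc1ccc([C@H]2Oc3ccc(Br)cc3[C@@H]2C2CC(=O)C=C3C2[C@H](c2cc(OC)cc(OC)c2)[C@@H](c2ccc(OC)cc2)O3)cc1 | intermediate
23 | C5'-phenylselanyl derivative of 22 | COc1ccc([C@H]2Oc3ccc(Br)cc3[C@@H]2C2C([Se]c3ccccc3)C(=O)C=C3C2[C@H](c2cc(OC)cc(OC)c2)[C@@H](c2ccc(OC)cc2)O3)cc1 | intermediate
24 | C5'-phenylseleninyl derivative of 22 (selenoxide) | COc1ccc([C@H]2Oc3ccc(Br)cc3[C@@H]2C2C([Se](=O)c3ccccc3)C(=O)C=C3C2[C@H](c2cc(OC)cc(OC)c2)[C@@H](c2ccc(OC)cc2)O3)cc1 | intermediate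
25 | 4',5'-didehydro derivative of 22 (3,3a-dihydrobenzofuran-6(2H)-one, cross-conjugated dienone) | COc1ccc([C@H]2Oc3ccc(Br)cc3[C@@H]2C2=CC(=O)C=C3C2[C@H](c2cc(OC)cc(OC)c2)[C@@H](c2ccc(OC)cc2)O3)cc1 | intermediate
26 | (2S,3S)-4-[(2S,3S)-5-bromo-2-(4-methoxyphenyl)-2,3-dihydrobenzofuran-3-yl]-3-(3,5-dimethoxyphenyl)-2-(4-methoxyphenyl)-2,3-dihydrobenzofuran-6-ol | COc1ccc([C@H]2Oc3ccc(Br)cc3[C@@H]2c2cc(O)cc3c2[C@H](c2cc(OC)cc(OC)c2)[C@@H](c2ccc(OC)cc2)O3)cc1 | intermediate
27 | 3,5-dimethoxystyrene | C=Cc1cc(OC)cc(OC)c1 | starting material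
28 | (2S,3S)-4-{(2S,3S)-5-[(E)-3,5-dimethoxystyryl]-2-(4-methoxyphenyl)-2,3-dihydrobenzofuran-3-yl}-3-(3,5-dimethoxyphenyl)-2-(4-methoxyphenyl)-2,3-dihydrobenzofuran-6-ol | COc1ccc([C@H]2Oc3ccc(/C=C/c4cc(OC)cc(OC)c4)cc3[C@@H]2c2cc(O)cc3c2[C@H](c2cc(OC)cc(OC)c2)[C@@H](c2ccc(OC)cc2)O3)cc1 | intermediate
29 | trans-diptoindonesin B, (2S,3S,2'S,3'S) | Oc1ccc([C@H]2Oc3ccc(/C=C/c4cc(O)cc(O)c4)cc3[C@@H]2c2cc(O)cc3c2[C@H](c2cc(O)cc(O)c2)[C@@H](c2ccc(O)cc2)O3)cc1 | target

Total step count: 14. Longest linear sequence: 10 (steps 5–14). The lactone branch (steps 1–4) is convergent.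

Steps most likely to fail

Step 11. The conjugate addition may stall because both bond-forming carbons are flanked by tertiary centres. The acyl transfer may also stall because the released C2' alkoxide re-attacks and regenerates the lactone. The fallback uses only known reactions and replaces the cyclic acyl donor by an acyclic methyl ester whose leaving group cannot return. It sets out from 8 and rejoins the route at 22.
- Saponification of 8 with KOH gives potassium hydroxy carboxylate F1.
- MeI in DMF converts it into methyl hydroxy ester F2, which is silylated at once (TBSCl, imidazole) to tert-butyldimethylsilyl ether F3.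
- LiN(i-Pr)2/TMSCl gives ketene silyl acetal F4.
- Its Mukaiyama–Michael addition to 18 (Tf2NH cat.) gives silyl enol ether adduct F5.
- KOtBu cyclises this 5-oxohexanoate in the classical way to silyloxy dione F6.
- HF·pyridine removes the silyl group to give 21, which dehydrates under the acidic conditions to 22.

Step 3. Racemisation at the α-aryl centre may lag behind hydride transfer, or the catalyst may discriminate poorly between the two substrate antipodes. Because step 4 turns diastereomeric leakage into enantiomeric leakage, either process erodes the optical purity of the whole primed half. The fallback replaces asymmetric catalysis by classical resolution. It sets out from 5 and rejoins at 8.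
- NaBH4 in MeOH, followed by CF3CO2H/CH2Cl2 on the crude racemic forms of 6 and 7, gives racemic trans-lactone F7.
- AlMe3-mediated aminolysis with (S)-1-phenylethylamine gives hydroxy amide F8 and diastereomeric hydroxy amide F9, which are separated by crystallisation or chromatography.
- F8 is re-lactonised with TsOH in hot toluene to 8, with recovery of the amine.

Step 14. The six-fold Lewis-acid ether cleavage may be accompanied by protonation and oligomerisation of the electron-rich stilbene. Ring-opened benzylic cations may also be captured before they re-close. The fallback cleaves the ethers before the stilbene exists and finishes with a mild transesterification. It sets out from 26 and rejoins at 29.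
- BBr3 cleaves the four ethers of 26 to pentaphenol bromide F10.
- Ac2O/pyridine gives pentaacetate F11.
- Heck coupling with 3,5-diacetoxystyrene under the conditions of step 13 gives heptaacetate F12.
- Catalytic K2CO3 in MeOH at 0 °C under argon releases 29.

Further compounds
F1 | step 11 | potassium (3R,4S)-3-(3,5-dimethoxyphenyl)-4-hydroxy-4-(4-methoxyphenyl)butanoate | [K+].[O-]C(=O)C[C@H](c1cc(OC)cc(OC)c1)[C@H](O)c1ccc(OC)cc1
F2 | step 11 | methyl (3R,4S)-3-(3,5-dimethoxyphenyl)-4-hydroxy-4-(4-methoxyphenyl)butanoate | COC(=O)C[C@H](c1cc(OC)cc(OC)c1)[C@H](O)c1ccc(OC)cc1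
F3 | step 11 | methyl (3R,4S)-4-[(tert-butyldimethylsilyl)oxy]-3-(3,5-dimethoxyphenyl)-4-(4-methoxyphenyl)butanoate | COC(=O)C[C@H](c1cc(OC)cc(OC)c1)[C@H](O[Si](C)(C)C(C)(C)C)c1ccc(OC)cc1
F4 | step 11 | O-methyl O-trimethylsilyl ketene acetal of F3 | COC(O[Si](C)(C)C)=C[C@H](c1cc(OC)cc(OC)c1)[C@H](O[Si](C)(C)C(C)(C)C)c1ccc(OC)cc1
F5 | step 11 | Michael adduct of F4 and 18 as its trimethylsilyl enol ether (C3a', C4' unassigned) | COc1ccc([C@H]2Oc3ccc(Br)cc3[C@@H]2C(C=C(C)O[Si](C)(C)C)C(C(=O)OC)[C@H](c2cc(OC)cc(OC)c2)[C@H](O[Si](C)(C)C(C)(C)C)c2ccc(OC)cc2)cc1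
F6 | step 11 | O-tert-butyldimethylsilyl ether of 21 | COc1ccc([C@H]2Oc3ccc(Br)cc3[C@@H]2C2CC(=O)CC(=O)C2[C@H](c2cc(OC)cc(OC)c2)[C@H](O[Si](C)(C)C(C)(C)C)c2ccc(OC)cc2)cc1
F7 | step 3 | (±)-trans-4-(3,5-dimethoxyphenyl)-5-(4-methoxyphenyl)dihydrofuran-2(3H)-one | O=C1C[C@H](c2cc(OC)cc(OC)c2)[C@@H](c2ccc(OC)cc2)O1.O=C1C[C@@H](c2cc(OC)cc(OC)c2)[C@H](c2ccc(OC)cc2)O1
F8 | step 3 | (3R,4S)-3-(3,5-dimethoxyphenyl)-4-hydroxy-4-(4-methoxyphenyl)-N-[(S)-1-phenylethyl]butanamide | C[C@H](NC(=O)C[C@H](c1cc(OC)cc(OC)c1)[C@H](O)c1ccc(OC)cc1)c1ccccc1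
F9 | step 3 | (3S,4R)-3-(3,5-dimethoxyphenyl)-4-hydroxy-4-(4-methoxyphenyl)-N-[(S)-1-phenylethyl]butanamide | C[C@H](NC(=O)C[C@@H](c1cc(OC)cc(OC)c1)[C@@H](O)c1ccc(OC)cc1)c1ccccc1
F10 | step 14 | pentaphenol corresponding to 26 (all four methyl ethers cleaved, C5 bromide retained) | Oc1ccc([C@H]2Oc3ccc(Br)cc3[C@@H]2c2cc(O)cc3c2[C@H](c2cc(O)cc(O)c2)[C@@H](c2ccc(O)cc2)O3)cc1
F11 | step 14 | pentaacetate of F10 | CC(=O)Oc1ccc([C@H]2Oc3ccc(Br)cc3[C@@H]2c2cc(OC(C)=O)cc3c2[C@H](c2cc(OC(C)=O)cc(OC(C)=O)c2)[C@@H](c2ccc(OC(C)=O)cc2)O3)cc1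
F12 | step 14 | trans-diptoindonesin B heptaacetate | CC(=O)Oc1ccc([C@H]2Oc3ccc(/C=C/c4cc(OC(C)=O)cc(OC(C)=O)c4)cc3[C@@H]2c2cc(OC(C)=O)cc3c2[C@H](c2cc(OC(C)=O)cc(OC(C)=O)c2)[C@@H](c2ccc(OC(C)=O)cc2)O3)cc1
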